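**Retrosynthetic overview**
- Ring C is the only ring made, since rings A and B are bought as arenes, and it is closed last. A retro-oxa-Michael cut at O1–C2 opens the flavanone to the free 2'-hydroxychalcone 3',5-diprenylbutein, which is the chalcone-isomerase disconnection. A chiral bifunctional catalyst sets C2 (S) in this closure.
- Both aryl–prenyl C–C bonds are cut by a double retro-aromatic-Claisen step, back to the 4,4'-bis(1,1-dimethylallyl) ether of butein. The prenyl groups therefore arrive after the C6–C3–C6 skeleton.
- Both aryl O–C bonds come from palladium-catalysed tert-prenylation of the two most acidic phenols of butein with a carbonate of 2-methylbut-3-en-2-ol.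
- The Cα=Cβ bond comes from an acid Claisen–Schmidt condensation of 2,4-dihydroxyacetophenone and 3,4-dihydroxybenzaldehyde. No protecting group is used anywhere.

Assumption: the quinidine-derived thiourea of step 5 is taken to give the 2S series and its quinine-derived pseudoenantiomer the 2R series. This is checked on the first run by circular dichroism (2S-flavanones show a negative band near 290 nm and a positive band near 330 nm).

Step 1
Reactants: 1 2,4-dihydroxyacetophenone; 2 3,4-dihydroxybenzaldehyde
Product: 4 butein [(E)-2',3,4,4'-tetrahydroxychalcone], via aldol adduct 3 (not isolated)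
Conditions: dry HCl gas, abs. EtOH, 0 °C → rt, 12 h, Ar
Reagents that add atoms: none
Why: Acid-catalysed Claisen–Schmidt (crossed aldol) condensation, in which the enol of 1 adds to the protonated aldehyde (a good electrophile only while its para-hydroxyl stays un-ionised) and dehydration of 3 gives the conjugated E-enone, so the free phenols need no protection and no acid-sensitive prenyl group is present yet.

Step 2
Reactants: 5 2-methylbut-3-en-2-ol
Product: 7 tert-butyl 2-methylbut-3-en-2-yl carbonate, via lithium alkoxide 6 (not isolated)
Conditions: n-BuLi (1.05 equiv), THF, −78 → 0 °C; Boc2O (1.05 equiv), 0 °C → rt; H2O quench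
Reagents that add atoms: di-tert-butyl dicarbonate, CC(C)(C)OC(=O)OC(=O)OC(C)(C)C
Why: Alkoxide acylation (Boc transfer), in which the tertiary lithium alkoxide attacks the dicarbonate and expels tert-butyl carbonate, the standard entry to mixed tertiary allylic carbonates.

Step 3
Reactants: 4 butein; 7 tert-butyl 2-methylbut-3-en-2-yl carbonate (2.2 equiv)
Product: 9 butein 4,4'-bis(1,1-dimethylallyl) ether, via mono-ether 8 (not isolated)
Conditions: Pd(PPh3)4 (5 mol %), THF, 0 °C, 3 h, Ar; filter through silica as soon as 8 is consumed
Reagents that add atoms: none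
Why: Tsuji–Trost O-allylation, in which zerovalent palladium ionises 7 with loss of CO2, the released tert-butoxide deprotonates only the two most acidic phenols (4'-OH para to the ketone first, then 4-OH para to the enone, while the 2'-OH is chelated and the 3-OH is weaker and soon flanked by a tertiary ether), and each phenoxide attacks the more substituted terminus of the 1,1-dimethylallyl palladium cation under kinetic control at 0 °C to give the tertiary ether.

Step 4
Reactants: 9 butein 4,4'-bis(1,1-dimethylallyl) ether
Product: 11 3',5-diprenylbutein, via half-rearranged chalcone 10 (not isolated)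
Conditions: degassed o-xylene (0.05 molar), 130–140 °C, 6 h, Ar, silanised flask; chromatography to remove any flavanone
Reagents that add atoms: none
Why: Double aromatic Claisen rearrangement ([3,3]-sigmatropic shift, then rearomatising tautomerisation), in which the gem-dimethyl groups lower the barrier and the allyl inversion turns each tertiary ether into a normal prenyl group; ring B can only deliver to C5 because C3 carries OH, ring A delivers to C3' between the two oxygens because the chelated 2'-hydroxyaryl ketone puts more double-bond character into C3'–C4' than into C4'–C5' (the preference shown by 4-allyloxy-2-hydroxyacetophenones), and the neutral apolar medium keeps the 2'-hydroxychalcone open.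

Step 5
Reactants: 11 3',5-diprenylbutein
Product: 12 (2S)-7,3',4'-trihydroxy-8,5'-diprenylflavanone (target CNP0315050.1)
Conditions: 1-[3,5-bis(trifluoromethyl)phenyl]-3-[(9R)-6'-methoxycinchonan-9-yl]thiourea (quinidine-derived, 20 mol %), PhMe–CH2Cl2 4:1 (0.05 molar), 10 °C, 48–72 h, Ar, stopped at about 90 % conversion; 5 % aq. citric acid wash; recrystallisation (CH2Cl2–hexane) to raise the ee
Reagents that add atoms: none
Why: Proposed new method: chalcone-isomerase-type enantioselective 6-endo-trig intramolecular oxa-Michael addition, in which the two thiourea N–H bonds bind the enone carbonyl (replacing the 2'-OH···O=C chelate and making C-β more electrophilic) while the quinuclidine nitrogen takes the proton of the released 2'-OH, so that this oxygen adds to the Si face of C-β inside the chiral pocket and, after ketonisation, C2 is set as S under kinetic control with almost no uncatalysed background because 6'-deoxychalcones are inert without a base; the closest known reaction types are the cinchona-thiourea-catalysed cyclisations of ester-activated alkylidene β-keto esters and of O-alkylated 2'-hydroxychalcones to flavanones, and what is new is the unactivated 6'-deoxy enone carrying four free phenols.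

**Compound list**
1 | 2,4-dihydroxyacetophenone | CC(=O)c1ccc(O)cc1O | starting material
2 | 3,4-dihydroxybenzaldehyde | O=Cc1ccc(O)c(O)c1 | starting material
3 | 1-(2,4-dihydroxyphenyl)-3-(3,4-dihydroxyphenyl)-3-hydroxypropan-1-one (racemic aldol adduct) | O=C(CC(O)c1ccc(O)c(O)c1)c1ccc(O)cc1O | intermediate
4 | butein, (E)-1-(2,4-dihydroxyphenyl)-3-(3,4-dihydroxyphenyl)prop-2-en-1-one | O=C(/C=C/c1ccc(O)c(O)c1)c1ccc(O)cc1O | intermediate
5 | 2-methylbut-3-en-2-ol | CC(C)(O)C=C | starting material
6 | lithium 2-methylbut-3-en-2-olate | [Li+].[O-]C(C)(C)C=C | intermediate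
7 | tert-butyl 2-methylbut-3-en-2-yl carbonate | CC(C)(C)OC(=O)OC(C)(C)C=C | intermediate
8 | (E)-3-(3,4-dihydroxyphenyl)-1-[2-hydroxy-4-(2-methylbut-3-en-2-yloxy)phenyl]prop-2-en-1-one | O=C(/C=C/c1ccc(O)c(O)c1)c1ccc(OC(C)(C)C=C)cc1O | intermediate
9 | (E)-1-[2-hydroxy-4-(2-methylbut-3-en-2-yloxy)phenyl]-3-[3-hydroxy-4-(2-methylbut-3-en-2-yloxy)phenyl]prop-2-en-1-one | O=C(/C=C/c1ccc(OC(C)(C)C=C)c(O)c1)c1ccc(OC(C)(C)C=C)cc1O | intermediate
10 | (E)-3-[3,4-dihydroxy-5-(3-methylbut-2-enyl)phenyl]-1-[2-hydroxy-4-(2-methylbut-3-en-2-yloxy)phenyl]prop-2-en-1-one | O=C(/C=C/c1cc(O)c(O)c(CC=C(C)C)c1)c1ccc(OC(C)(C)C=C)cc1O | intermediate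
11 | 3',5-diprenylbutein, (E)-1-[2,4-dihydroxy-3-(3-methylbut-2-enyl)phenyl]-3-[3,4-dihydroxy-5-(3-methylbut-2-enyl)phenyl]prop-2-en-1-one | O=C(/C=C/c1cc(O)c(O)c(CC=C(C)C)c1)c1ccc(O)c(CC=C(C)C)c1O | intermediate
12 | (2S)-2-[3,4-dihydroxy-5-(3-methylbut-2-enyl)phenyl]-7-hydroxy-8-(3-methylbut-2-enyl)-2,3-dihydrochromen-4-one | CC(C)=CCc1cc([C@@H]2CC(=O)c3ccc(O)c(CC=C(C)C)c3O2)cc(O)c1O | target

**Total step count:** 5.
**Longest linear sequence:** 4 (steps 1, 3, 4, 5; the branch through step 2 is equally long).
The single stereocentre is set in the last step. After that, 12 is kept away from base and heat, because 4'-hydroxyflavanones racemise by ring opening.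

**Steps most likely to fail** (in route order; step 5 is the riskiest)

Risk at step 3:
- Four phenols compete, so some 3-O-ether or tris-ether may form.
- The ethers of such acidic phenols can be re-ionised by zerovalent palladium and drift to the linear prenyl ethers.

The fallback sets out from 1 and 2 and comes back at 9. It changes both the C–O bond-forming chemistry and the order of events.
- Each fragment is alkylated alone with 3-chloro-3-methylbut-1-yne (K2CO3, KI, catalytic CuI, acetone, reflux), where para-acyl selectivity is well established. This gives 1-[2-hydroxy-4-(2-methylbut-3-yn-2-yloxy)phenyl]ethanone F1 and 3-hydroxy-4-(2-methylbut-3-yn-2-yloxy)benzaldehyde F2.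
- KOH in EtOH at rt joins them to the bis(1,1-dimethylpropargyl) ether chalcone F3. The remaining meta-phenoxide does not deactivate the aldehyde.
- Semihydrogenation of both terminal alkynes (H2, Pd/CaCO3 poisoned with Pb(OAc)2, quinoline, EtOAc) then gives 9.

Risk at step 4:
- The tertiary ethers may ionise and lose isoprene instead of rearranging.
- Some C5' isomer may form.
- Part of 11 may close thermally to racemic flavanone.

The fallback sets out from 4 and comes back at 11. It uses primary allyl ethers, which cannot ionise.
- Allyl bromide (2.1 equiv) and K2CO3 in acetone give butein 4,4'-diallyl ether F4.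
- Double Claisen rearrangement at 190–200 °C in N,N-diethylaniline gives 3',5-diallylbutein F5. Any flavanone is reopened with aqueous KOH.
- Double cross-metathesis with excess 2-methylbut-2-ene (second-generation Hoveyda–Grubbs catalyst, CH2Cl2, 40 °C) converts both allyl groups into prenyl groups and gives 11.

Risk at step 5:
- The chelated, unactivated enone reacts slowly.
- The acidic 4'-OH can park the amine of the catalyst.
- The sense of induction rests on the stated assumption.
- The closure is reversible, so the ee decays near equilibrium.

The fallback sets out from 11 and comes back at 12. It replaces asymmetric catalysis by resolution with recycling.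
- NaOAc in refluxing EtOH closes 11 to racemic 7,3',4'-trihydroxy-8,5'-diprenylflavanone F6.
- Preparative chiral supercritical-fluid chromatography on an amylose tris(3,5-dimethylphenylcarbamate) phase delivers 12 and the (2R)-flavanone F7.
- F7 is reopened with aqueous KOH and acidified to return 11 for the next cycle.

**Further compounds**
F1 | step 3 | 1-[2-hydroxy-4-(2-methylbut-3-yn-2-yloxy)phenyl]ethanone | CC(=O)c1ccc(OC(C)(C)C#C)cc1O
F2 | step 3 | 3-hydroxy-4-(2-methylbut-3-yn-2-yloxy)benzaldehyde | O=Cc1ccc(OC(C)(C)C#C)c(O)c1
F3 | step 3 | (E)-1-[2-hydroxy-4-(2-methylbut-3-yn-2-yloxy)phenyl]-3-[3-hydroxy-4-(2-methylbut-3-yn-2-yloxy)phenyl]prop-2-en-1-one | O=C(/C=C/c1ccc(OC(C)(C)C#C)c(O)c1)c1ccc(OC(C)(C)C#C)cc1O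
F4 | step 4 | (E)-1-(4-allyloxy-2-hydroxyphenyl)-3-(4-allyloxy-3-hydroxyphenyl)prop-2-en-1-one | O=C(/C=C/c1ccc(OCC=C)c(O)c1)c1ccc(OCC=C)cc1O
F5 | step 4 | (E)-1-(3-allyl-2,4-dihydroxyphenyl)-3-(5-allyl-3,4-dihydroxyphenyl)prop-2-en-1-one | O=C(/C=C/c1cc(O)c(O)c(CC=C)c1)c1ccc(O)c(CC=C)c1O
F6 | step 5 | racemic 7,3',4'-trihydroxy-8,5'-diprenylflavanone | CC(C)=CCc1cc(C2CC(=O)c3ccc(O)c(CC=C(C)C)c3O2)cc(O)c1O
F7 | step 5 | (2R)-7,3',4'-trihydroxy-8,5'-diprenylflavanone | CC(C)=CCc1cc([C@H]2CC(=O)c3ccc(O)c(CC=C(C)C)c3O2)cc(O)c1O
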